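If a solid substrate enters solution over hours and the dissolved substrate can leave by two routes, the target of this flask can be reckoned from the charge and two small losses.

    solid substrate + protic impurity → quenched substrate (k1 = 57 /M/h)
    solid product ⇌ target, rate k2*(cs2 - [target]) while solid is left; crystals form when [target] > cs2 (cs2 = 0.093 M, k2 = 3.8 /h)
    dissolved substrate + coupling partner → target (k3 = 0.80 /M/h)
    2 dissolved substrate → side product (k4 = 0.21 /M/h)
    solid substrate ⇌ dissolved substrate, rate k5*(cs5 - [dissolved substrate]) while solid is left; crystals form when [dissolved substrate] > cs5 (cs5 = 0.089 M, k5 = 0.37 /h)

solid substrate 0.25 M; coupling partner 0.375 M; protic impurity 5.00 mM; time 15 d

- percent here means solid substrate units held: one side product counts as two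
- what is said of target includes solid product
- where a step has two of a species, its rate is k times that concentration squared, and two are used at each turn
- solid substrate, solid product is a solid; its amount is given per volume of the solution
- at the start none of the solid substrate is in solution
- what has only dissolved of solid substrate counts as not reacted
- the reaction counts as stopped when no species that holds the solid substrate changes by six tenths of a point or more over the second half of the time
- run time (flask): 15 d

- why nothing more happens at 15 d, or that something still does (for what has run out or reacted, a solid counts together with what of it has only dissolved) (all of the solid substrate has reacted / the coupling partner has run out first / forward and back rates have come level / it is still moving)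
- amount of target at 15 d, in percent of the solid substrate charged

Two chemists dispute this flask, counting in fractions of the solid substrate charged: b is coupling partner, a dissolved substrate. Both write off 2.00% to the protic impurity. The first sees a limiting-reagent problem: b starts at 1.50, above the one equivalent needed, so coupling takes the rest and target reaches 98.0%.

The second, whose side I take, asks what share of the substrate leaving solution goes to side product. Per dissolved substrate, that step runs at twice its constant times a, and coupling at its constant times b; in their ratio the charge cancels. The level a is quasi-steady, where dissolution matches coupling, which is pseudo-first-order in dissolved substrate. With b at its charge this gives a = 0.197, and the side step's share of the two routes, the leak, is 6.44%.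

When half the charge has coupled, b is 1.00, a is 0.231, and the leak is 10.8%, larger than with b at its charge. Once the solid is gone, a falls, so I take the mean, 8.63%, apply it to what the protic impurity spares, and commit to target 89.5%. I expect the substrate to be consumed, since the half-life of dissolved substrate by coupling alone, with coupling partner as charged, is 0.096 d, far shorter than 15 d.

The forecast gives target 89.3%, within 87.5% to 91%, states that all of the solid substrate has reacted, and stands with the second chemist: “coupling beats dimerisation by about ten to one”.

The simulation shows that all of the solid substrate has reacted: this flask holds target 89.9% and side product 8.15% at 15.0 d, which is 8.31% of what the protic impurity spared, close to the leak of 8.63%, while the first chemist's figure stands 8.1 percentage points too high.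

The neighbour flask with 1.5 M of coupling partner starts at b = 6.00 equiv. There, with b at its charge, a is 0.0839, and the leak drops from 6.44% to 0.729%. At half coupled, a is 0.0896 and the leak 0.848%, so the mean is 0.788% and the reckoned target 97.2%. That neighbour flask ends with side product at 0.753%, and 84% of its coupling partner remains. This is the first chemist's ground: its target is 97.2%, 0.80 points below the 98.0% of that view.

(Its constants come from no measurement, and the outcome is calculated.)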